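Count what is left.

| setting | midnight | dawn | summer | flask |
|---|---|---|---|---|
| left-handed substrate | 11 mM | 24 mM | 16 mM | 16 mM |
| right-handed substrate | 11 mM | 24 mM | 16 mM | 16 mM |
| solid reagent | 40 mM | 40 mM | 60 mM | 40.0 mM |
| remark | run made earlier | run made earlier | run made earlier |  |
| time |  |  |  | 3.0 h |

| run | time / h | left-handed product / % | right-handed product / % |
|---|---|---|---|
| midnight | 0.500 | 14 | 6 |
| midnight | 1.00 | 20 | 14 |
| midnight | 1.50 | 30 | 25 |
| midnight | 2.00 | 35 | 30 |
| midnight | 2.50 | 38 | 35 |
| midnight | 3.00 | 41 | 38 |
| midnight | 4.00 | 44 | 46 |
| dawn | 0.200 | 3 | 4 |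
| dawn | 0.500 | 10 | 3 |
| dawn | 1.00 | 16 | 9 |
| dawn | 1.50 | 23 | 21 |
| dawn | 2.00 | 31 | 25 |
| dawn | 3.00 | 39 | 35 |
| dawn | 4.00 | 40 | 38 |
| summer | 0.250 | 4 | 2 |
| summer | 0.500 | 8 | 5 |
| summer | 1.00 | 21 | 14 |
| summer | 2.00 | 35 | 29 |
| summer | 4.00 | 44 | 42 |

(standard deviation of a reading: 1.5 percentage points)

- partner is single-handed; left-handed substrate and right-handed substrate are mirror images of each other, charged as a racemate, each of them at the stated concentration
- solid reagent is a solid; its amount is given per volume of the solution
- on the list of suspects stand: solid reagent <-> partner; 2 partner -> homo dimer; partner + left-handed substrate -> left-handed product; left-handed substrate <-> right-handed substrate; partner + right-handed substrate -> right-handed product; left-handed product <-> right-handed product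
- at the start none of the solid reagent is in solution
- an excess is below zero if the other one leads
- the handed part of partner does not stay in what it makes, so the products of the two hands are mirror images too

- excess of left-handed product over right-handed product in the product at 4.0 min
- excess of left-handed product over right-handed product in the product at 3.0 h
- part of the left-handed substrate and right-handed substrate charged together that has reacted at 3.0 h

**The measure.** I take the fraction of both substrates left, invert it, take the logarithm and divide by the time. The readings give 0.520 h⁻¹ for the midnight run over 3.00 h. They give 0.449 h⁻¹ for the dawn run over 3.00 h.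

**The start.** The dawn run begins lower, at 0.279 h⁻¹ over 0.500 h. That is a factor 0.621 of its three-hour reading, because partner must first dissolve.

**The slowing.** More substrate lowers the measure. Going from 11 mM to 24 mM of c(left-handed substrate) multiplies it by 0.863. Between these runs, at 16 mM, I read 0.493 h⁻¹. This is the fraction-left constant, a pseudo-first-order constant averaged over the run. More solid reagent does not raise it: the summer run, with 60 mM, reads 0.492 h⁻¹ over 4.00 h.

**The end.** Over 3.0 h the exponent grows to 1.48, so I expect 77.2 % reacted. The excesses I leave to the flask. The forecast says 39 %, 5 % and 76 %, the last below mine, from the view that “The runs behave as first order in substrate”.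

**The flask.** It gives 45.9 %, 2.50 % and 78.8 %.

    solid reagent ⇌ partner, rate k1*(cs1 - [partner]) while solid is left; crystals form when [partner] > cs1 (solubility = 5.60 mM, k = 0.0800 min⁻¹)
    2 partner → homo dimer (k = 0.140 L mol⁻¹ min⁻¹)
    partner + left-handed substrate → left-handed product (k = 4.12 L mol⁻¹ min⁻¹)
    left-handed substrate ⇌ right-handed substrate (k = 0.00521 min⁻¹)
    partner + right-handed substrate → right-handed product (k = 1.45 L mol⁻¹ min⁻¹)
    left-handed product ⇌ right-handed product (k = 0.0146 min⁻¹)

**The comparison.** In the flask the reacted part gives a fraction-left constant, averaged over 3.0 h, of 0.516 h⁻¹ against my 0.493 h⁻¹. The half-life of left-handed product by its forward step to right-handed product alone is 0.79 h, short against 3.0 h, and the excess in the flask stands at 2.50 % by then. A neighbour flask with 16 mM of solid reagent has 0 % of that solid left at 3.0 h and 49.3 % reacted. Its constant is 0.227 h⁻¹, a factor 0.440 of the flask's.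

The numbers in the tables stem from a simulated flask from invented constants; the scatter is artificial.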